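## Analysis of the target

Atom numbering, used for the target and all intermediates: C1 is the bridgehead with prenyl, C2 a C=O, C3 carries the aroyl group, C4 is the enol carbon. C5 is the bridgehead with the C10 side arm, C6 is CH2, C7 is CH(prenyl), C8 is CMe2, C9 is the bridge C=O. O2, O4 and O9 are the oxygens on C2, C4 and C9. The side arm is C29H2–C30H(prenyl)–C31(Me)=CH2.

- The target 24 is a type B polyprenylated acylphloroglucinol, a bicyclo[3.3.1]nonane-2,4,9-trione. Ring B (C1–C2–C3–C4–C5–C9) is a dearomatised phloroglucinol with the vanilloyl group on C3. Ring A (C1–C9–C5–C6–C7–C8) is the bridge C6–C7–C8 laid across C5 and C1.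
- There are four stereocentres. The quaternary bridgeheads C1 (R) and C5 (R) fix each other through the bridge. At C7 (R) the prenyl group is endo, that is cis to the C2–C3–C4 bridge, so ring A is a boat. C30 (S) is remote, and no ring relays it to the core.
- The hardest bond is C1–C8, which joins two fully substituted carbons.
- The hardest relation is 7-endo. A bridging reaction that is free to choose runs through a chair with an equatorial, exo C7 substituent.
- The deciding feature sits on C5, which carries two lavandulyl units: C6–C7–C8, closed onto C1, and C29–C30–C31, open. The SMILES shows that they have opposite absolute sense. C7 corresponds to (S)-lavandulol and C30 to (R)-lavandulol.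
- Two consequences follow. The racemic C10 alcohol contains both arms. The biomimetic precursor with both arms open has the plane of ring B as a mirror plane and is achiral, so any reversible protonation of the isopropenyl groups erases the absolute configuration.
- Sensitive groups are three prenyl alkenes and one isopropenyl alkene, the acidic enol O4–H (it adds to C31 under Brønsted acid and closes a pyran), a free phenol, and a non-enolisable 1,3-dicarbonyl array open to retro-Claisen cleavage.

## Retrosynthetic reasoning

**24 to 23.** Only two groups are removed: the methyl group on O2 and the silyl group on the phenol. Both fall to hydroxide in one operation. Base is chosen because the enol/isopropenyl pair of 24 does not tolerate acid.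

**23 to 21 (key disconnection).**
- C1–C8 is cut and C8 is reconnected to O9.
- This is the most hindered bond, and cutting it removes the bridge. The bridged [3.3.1] system becomes a fused chromane-type dienone that comes from a flat arene.
- C8 is parked on O9, not left as an open alkene, for three reasons. The O9–C8 bond is the only constitutional difference between the two C5 arms, so it alone keeps 21 chiral. The pyran ring is the relay that sets C5. The doubly vinylogous ester oxygen is also the leaving group.
- The forward reaction must ionise C8–O9 without any Brønsted acid and return C8 to carbon C1.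

**21 to 17 + 19.**
- C5–C29 is cut, which is the dearomatisation.
- Ring B of 17 is a flat, fully substituted arene with a single stereocentre, C7.
- The alkyl group enters C5 last and anti to the C7 prenyl group on the pyran ring. This "alkyl last" order is what leads to the 7-endo series.
- Only O4 is left free in 17, so only its ortho carbons are activated, and C3 is blocked by the acyl group.

**17 to 15 to 14.** The C1–prenyl bond is cut. The prenyl group is brought in after the pyran is closed, because an ortho-prenyl phenol would not survive the acid closure. C1 is the only free ring carbon and is para to the only free hydroxyl. O-prenylation followed by a para-Claisen shift therefore delivers it without a regiochemical choice.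

**14 to 12 to 8 + 10, and 8 to 6 + 4.**
- The O9–C8 bond of the pyran, the C3–acyl bond and the C5–C6 bond are cut in turn.
- The last two are aryllithium reactions on the symmetric ether 6, whose acetal groups choose the sites.
- The pyran closes at a stage where O4–H is tied up by the ketone and O9–H is free.

**4 and 19 to 1.** Both arms are the two enantiomers of one alcohol. A single resolution of (±)-lavandulol 1 gives 2 for the ring arm and 3 for the side arm, and nothing is discarded.

## Alternatives that were turned down

**Alternative 1:** the textbook α,α'-annulation (Effenberger cyclisation).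
- Disconnection: C1–C2 and C4–C5.
- Forward step: the ring A enol ether A1 is bis-acylated with malonyl dichloride A2, and C3 is aroylated later.
- Stereochemistry: both acyl bonds form axially on the half-chair that keeps the C7 prenyl group equatorial, that is anti to it. This gives the 7-exo bicycle A3. C7 has no acidifying neighbour, so the error cannot be repaired.
- Economy: A1 already holds C7, C30 and the C8 quaternary carbon, so the key step sets nothing that is hard. It also has to acylate a tetrasubstituted enol ether next to C8.

**Alternative 2:** one-pot [3+3] alkylative dearomatisation–annulation.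
- Disconnection: C5–C6 and C1–C8 together.
- Forward step: the arene A4 reacts with the bis-electrophile A5 by Michael addition, acetate loss and a second Michael addition, to give the 7-formyl bicycle A6.
- Regiochemistry: C1 (prenyl) and C5 (side arm) differ only by remote branching. The first bond forms at C1 as readily as at C5, which places C8 next to the wrong bridgehead.
- C7: it becomes epimerisable next to the aldehyde and settles in the exo chair form. Four more steps are needed to turn CHO into prenyl.
- Absolute configuration: nothing relates the core to C30.

**Alternative 3:** ring A first, Dieckmann-type closure.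
- Disconnection: C3–C4.
- Forward step: the enolate of the C1 acetyl group of A7 attacks the C5 ester to give the trione A8, which is then aroylated at C3.
- Merit: it is reliable and gives the endo series, because the alkyl groups are put on ring A anti to C7.
- Reason for rejection: the key step forms one unhindered bond and no stereocentre. All four stereocentres, both quaternary bridgeheads and the C1–C8 vicinal pair must already be in A7. They would be built by a linear series of enolate alkylations, plus a separate enantioselective entry to ring A that has to match the chiral side arm. The precursor is as complex as the product.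

Key step: step 13

Assumption: 24 is treated as the rapidly equilibrating enol tautomers of the 2,4,9-trione and is written as the C4 enol of the given SMILES. Compounds 1, 5 and 9 are taken as commercial.

## Steps

Step 1
Reactants: 1 (±)-lavandulol
Product: 2 (S)-lavandulol, together with 3 (R)-lavandulyl acetate (both isolated)
Conditions: immobilised Candida antarctica lipase B, vinyl acetate, MTBE, rt, stopped near half conversion; SiO2
Reagents that add atoms: vinyl acetate, C=COC(C)=O
Why: Lipase-catalysed kinetic resolution by irreversible transesterification with an enol ester; the enzyme should acylate the (R)-alcohol faster, and alcohol 2 and ester 3 are separated by chromatography. Both halves are used, because the target holds one lavandulyl unit of each sense.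

Step 2
Reactants: 2 (S)-lavandulol
Product: 4 (S)-lavandulyl iodide
Conditions: I2, PPh3, imidazole, CH2Cl2, 0 °C
Reagents that add atoms: iodine, II
Why: Appel-type iodination, SN2 at the primary carbon; the stereocentre is not touched, and the neutral medium avoids homoallyl/cyclopropylcarbinyl rearrangement.

Step 3
Reactants: 5 5-methoxyresorcinol
Product: 6 1-methoxy-3,5-bis(methoxymethoxy)benzene
Conditions: MOMCl, i-Pr2NEt, CH2Cl2, 0 °C to rt
Reagents that add atoms: chloromethyl methyl ether, COCCl
Why: Standard acetal protection of both phenols; the two OMOM groups are the directing groups of steps 4 and 6, and the methyl ether stays as O2–Me.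

Step 4
Reactants: 6 1-methoxy-3,5-bis(methoxymethoxy)benzene; 4 (S)-lavandulyl iodide
Product: 8 5-methoxy-1,3-bis(methoxymethoxy)-2-[(2R)-5-methyl-2-(prop-1-en-2-yl)hex-4-enyl]benzene, via aryllithium 7 (not isolated)
Conditions: n-BuLi, THF, 0 °C; then 4, DMPU, −78 °C to rt
Reagents that add atoms: none
Why: Directed ortho-metalation at the site between the two chelating OMOM groups, then SN2 alkylation of the aryllithium with the primary iodide; this forms C5–C6. The stereocentre (future C7) is β to the reacting carbon and is untouched; its descriptor changes only through CIP priorities.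

Step 5
Reactants: 9 methyl vanillate
Product: 10 methyl 3-methoxy-4-(triisopropylsilyloxy)benzoate
Conditions: TIPSCl, imidazole, DMF, rt
Reagents that add atoms: triisopropylsilyl chloride, CC(C)[Si](Cl)(C(C)C)C(C)C
Why: Silylation of the phenol; the aryl TIPS ether should stand aryllithium, catalytic acid, 190 °C, LiHMDS and cold MeAlCl2, and it falls to hydroxide in step 14.

Step 6
Reactants: 8 arene from step 4; 10 methyl 3-methoxy-4-(triisopropylsilyloxy)benzoate
Product: 12 {6-methoxy-2,4-bis(methoxymethoxy)-3-[(2R)-5-methyl-2-(prop-1-en-2-yl)hex-4-enyl]phenyl}[3-methoxy-4-(triisopropylsilyloxy)phenyl]methanone, via aryllithium 11 (not isolated)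
Conditions: n-BuLi, TMEDA, THF, 0 °C; then 10, −78 to 0 °C
Reagents that add atoms: none
Why: Second directed ortho-metalation at one of the two equivalent positions between OMe and OMOM (this defines C3), then acyl substitution on the ester. The ketone formed carries two ortho substituents and should resist a second addition.

Step 7
Reactants: 12 benzophenone from step 6
Product: 14 [(3R)-5-hydroxy-7-methoxy-2,2-dimethyl-3-(3-methylbut-2-enyl)chroman-6-yl][3-methoxy-4-(triisopropylsilyloxy)phenyl]methanone, via resorcinol 13 (not isolated)
Conditions: TsOH·H2O (cat.), MeOH, 50 °C; solvent change; TsOH (cat.), toluene, 40 °C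
Reagents that add atoms: none
Why: Acetal methanolysis, then Markovnikov intramolecular hydroalkoxylation of the isopropenyl group, which forms O9–C8 and the six-membered pyran. O4–H is locked in the hydrogen bond to the ketone, so the free O9–H should close. The prenyl alkene can only be protonated reversibly because no ring of reasonable size is open to it, and C7 is not touched.

Step 8
Reactants: 14 chroman phenol
Product: 15 5-O-prenyl ether of 14
Conditions: 3-methylbut-2-en-1-ol, PPh3, DIAD, THF, 0 °C to rt
Reagents that add atoms: 3-methylbut-2-en-1-ol, CC(C)=CCO
Why: Mitsunobu etherification of the only free hydroxyl (O4); the neutral medium spares the aryl silyl ether.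

Step 9
Reactants: 15 O-prenyl ether
Product: 17 [(3R)-5-hydroxy-7-methoxy-2,2-dimethyl-3,8-bis(3-methylbut-2-enyl)chroman-6-yl][3-methoxy-4-(triisopropylsilyloxy)phenyl]methanone, via ortho-dienone 16 (not isolated)
Conditions: PhNEt2, 190 °C
Reagents that add atoms: none
Why: para-Claisen rearrangement. The [3,3] shift goes to a blocked ortho carbon (drawn at C5; a shift to C3 leads to the same product), then a Cope shift carries the group to C1, the only free position, and tautomerisation follows. The double inversion delivers a normal prenyl group.

Step 10
Reactants: 3 (R)-lavandulyl acetate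
Product: 18 (R)-lavandulol
Conditions: K2CO3 (cat.), MeOH, rt
Reagents that add atoms: none
Why: Base-catalysed transesterification; the stereocentre has no acidic hydrogen.

Step 11
Reactants: 18 (R)-lavandulol
Product: 19 (R)-lavandulyl triflate
Conditions: Tf2O, 2,6-lutidine, CH2Cl2, −78 °C; used cold at once
Reagents that add atoms: triflic anhydride, O=S(=O)(OS(=O)(=O)C(F)(F)F)C(F)(F)F
Why: O-sulfonylation without change at the stereocentre; low temperature and immediate use suppress participation of the homoallylic alkene.

Step 12
Reactants: 17 fully substituted chroman phenol; 19 (R)-lavandulyl triflate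
Product: 21 (3R,4aS)-7-methoxy-6-[3-methoxy-4-(triisopropylsilyloxy)benzoyl]-2,2-dimethyl-3,8-bis(3-methylbut-2-enyl)-4a-[(2S)-5-methyl-2-(prop-1-en-2-yl)hex-4-enyl]-3,4-dihydro-2H-chromen-5(4aH)-one, via lithium phenolate 20 (not isolated)
Conditions: LiHMDS, toluene–THF, −78 °C; then 19, −78 to 0 °C
Reagents that add atoms: none
Why: Alkylative dearomatisation, the ortho C-alkylation of a lithium acylphenolate with a primary triflate. Only O4 is anionic and lithium is chelated between O4 and the ketone, so the electrophile is delivered to an ortho carbon, of which C3 is blocked by the acyl group. The new centre C5 is set by axial attack anti to the C7 prenyl group, which leads directly to a chair pyran with equatorial prenyl and axial side arm, whereas syn attack would build a 1,3-diaxial contact.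

Step 13
Reactants: 21 chromane-fused dienone
Product: 23 O2-methyl, O-TIPS derivative of 24 (2-methoxybicyclo[3.3.1]non-2-ene-4,9-dione; atom numbering as above: 1S,5S,7R,30S, spatially identical to 24), via ion pair 22 (not isolated)
Conditions: MeAlCl2 (2.5 equiv), CH2Cl2, −78 to −20 °C; aq. Rochelle salt
Reagents that add atoms: none
Why: Proposed new method: MeAlCl2 chelates the C4 ketone and the aroyl carbonyl of 21, this drains the doubly vinylogous ester O9–C9=C1–C2=C3–C4=O, and the tertiary C8–O9 bond ionises to the ion pair 22 (tertiary C8 cation, aluminium dienolate with charge on O9, C1, C3 and O4). Recombination at O9 or O4 only gives back an ionisable tertiary ether, whereas recombination at C1 gives the C9 ketone and is irreversible, so the system should drain into 23; the closest known reaction types are the Lewis acid mediated 1,3 O-to-C rearrangement of enol ethers and vinyl acetals, the α-tert-alkylation of silyl enol ethers with tertiary chlorides and TiCl4 (which builds vicinal quaternary carbons) and the acid-mediated cation cyclisation of dearomatised acylphloroglucinols, and what is new is a tertiary alkyl group that moves from the enol oxygen to the enol carbon inside such a dienone. One ring is closed, ring A, by 6-(enolendo) attack of C1 on the trigonal C8 cation, while the pyran opens in the same event, so that a fused 6-6 system becomes the bridged [3.3.1] system. C1 is set by the tether: C6 stands on one face of ring B (C5, step 12), so C8 can reach C1 only from this face. C7 is carried in unchanged, and because C5 and C7 are trans on the pyran of 21, closure at C1 can only give the 7-endo series, with ring A born as a boat that keeps the prenyl group pseudo-equatorial. Arm selectivity: only the ring arm has a leaving group, and MeAlCl2 destroys every proton as methane, so the isopropenyl group of the side arm and the prenyl groups are never protonated, and proton loss from 22 is a dead end that costs material but cannot feed racemic material back. Site selectivity: C3 lies inside the aluminium chelate, bears the acyl group and shares its charge with three carbonyl groups, so C1 is the more nucleophilic carbon. The C2 methyl enol ether and the aryl TIPS ether should survive at or below −20 °C.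

Step 14
Reactants: 23 protected bicycle
Product: 24 target
Conditions: LiOH, dioxane–H2O, 90 °C; cold dil. HCl to pH 4
Reagents that add atoms: lithium hydroxide, [Li+].[OH-]
Why: Addition–elimination of hydroxide at C2 of the vinylogous methyl ester and cleavage of the electron-poor aryl silyl ether in one operation. The product is held as its unreactive trione anion, which protects the core, and the basic medium with a cold, barely acidic work-up keeps O4–H from adding to the isopropenyl group; no stereocentre is touched.

## Compound list

1 | (±)-lavandulol | C=C(C)C(CC=C(C)C)CO | starting material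
2 | (S)-lavandulol | C=C(C)[C@H](CC=C(C)C)CO | intermediate
3 | (R)-lavandulyl acetate | C=C(C)[C@@H](CC=C(C)C)COC(C)=O | intermediate
4 | (S)-lavandulyl iodide | C=C(C)[C@H](CC=C(C)C)CI | intermediate
5 | 5-methoxyresorcinol | COc1cc(O)cc(O)c1 | starting material
6 | 1-methoxy-3,5-bis(methoxymethoxy)benzene | COCOc1cc(OC)cc(OCOC)c1 | intermediate
7 | 4-methoxy-2,6-bis(methoxymethoxy)phenyllithium | [Li]c1c(OCOC)cc(OC)cc1OCOC | intermediate
8 | C5-alkylated arene (ring arm attached) | C=C(C)[C@H](CC=C(C)C)Cc1c(OCOC)cc(OC)cc1OCOC | intermediate
9 | methyl vanillate | COC(=O)c1ccc(O)c(OC)c1 | starting material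
10 | methyl 3-methoxy-4-(triisopropylsilyloxy)benzoate | COC(=O)c1ccc(O[Si](C(C)C)(C(C)C)C(C)C)c(OC)c1 | intermediate
11 | aryllithium of 8 (Li at C3) | C=C(C)[C@H](CC=C(C)C)Cc1c(OCOC)cc(OC)c([Li])c1OCOC | intermediate
12 | bis-MOM benzophenone | C=C(C)[C@H](CC=C(C)C)Cc1c(OCOC)cc(OC)c(C(=O)c2ccc(O[Si](C(C)C)(C(C)C)C(C)C)c(OC)c2)c1OCOC | intermediate
13 | free resorcinol benzophenone | C=C(C)[C@H](CC=C(C)C)Cc1c(O)cc(OC)c(C(=O)c2ccc(O[Si](C(C)C)(C(C)C)C(C)C)c(OC)c2)c1O | intermediate
14 | (3R)-chroman phenol | CC1(C)Oc2cc(OC)c(C(=O)c3ccc(O[Si](C(C)C)(C(C)C)C(C)C)c(OC)c3)c(O)c2C[C@H]1CC=C(C)C | intermediate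
15 | O4-prenyl ether | CC1(C)Oc2cc(OC)c(C(=O)c3ccc(O[Si](C(C)C)(C(C)C)C(C)C)c(OC)c3)c(OCC=C(C)C)c2C[C@H]1CC=C(C)C | intermediate
16 | ortho-dienone with 1,1-dimethylallyl on C5 | C=CC(C)(C)C12C[C@@H](CC=C(C)C)C(C)(C)OC2=CC(OC)=C(C(=O)c3ccc(O[Si](C(C)C)(C(C)C)C(C)C)c(OC)c3)C1=O | intermediate
17 | (3R)-8-prenyl chroman phenol | CC1(C)Oc2c(CC=C(C)C)c(OC)c(C(=O)c3ccc(O[Si](C(C)C)(C(C)C)C(C)C)c(OC)c3)c(O)c2C[C@H]1CC=C(C)C | intermediate
18 | (R)-lavandulol | C=C(C)[C@@H](CC=C(C)C)CO | intermediate
19 | (R)-lavandulyl triflate | C=C(C)[C@@H](CC=C(C)C)COS(=O)(=O)C(F)(F)F | intermediate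
20 | lithium phenolate of 17 | CC1(C)Oc2c(CC=C(C)C)c(OC)c(C(=O)c3ccc(O[Si](C(C)C)(C(C)C)C(C)C)c(OC)c3)c([O-])c2C[C@H]1CC=C(C)C.[Li+] | intermediate
21 | (3R,4aS)-chromane-fused dienone | C=C(C)[C@@H](CC=C(C)C)C[C@@]12C[C@@H](CC=C(C)C)C(C)(C)OC2=C(CC=C(C)C)C(OC)=C(C(=O)c3ccc(O[Si](C(C)C)(C(C)C)C(C)C)c(OC)c3)C1=O | intermediate
22 | C8 cation / aluminium dienolate ion pair | C=C(C)[C@@H](CC=C(C)C)C[C@]1(C[C@@H](CC=C(C)C)[C+](C)C)C(=O)C(CC=C(C)C)=C(OC)C(C(=O)c2ccc(O[Si](C(C)C)(C(C)C)C(C)C)c(OC)c2)=C1O[Al-](C)(Cl)Cl | intermediate
23 | O2-methyl, O-TIPS derivative of the target | C=C(C)[C@@H](CC=C(C)C)C[C@@]12C[C@@H](CC=C(C)C)C(C)(C)[C@@](CC=C(C)C)(C(OC)=C(C(=O)c3ccc(O[Si](C(C)C)(C(C)C)C(C)C)c(OC)c3)C1=O)C2=O | intermediate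
24 | target | C=C(C)[C@@H](CC=C(C)C)C[C@@]12C[C@@H](CC=C(C)C)C(C)(C)[C@@](CC=C(C)C)(C(=O)C(C(=O)c3ccc(O)c(OC)c3)=C1O)C2=O | target

## Step count and least certain steps

Total step count: 14.
Longest linear sequence: 10 (steps 1, 2, 4, 6, 7, 8, 9, 12, 13, 14).

**Step 13 (key step, proposed new method).**
- The most likely failure is that proton loss from the tertiary cation outruns C–C bond formation. The new bond joins two fully substituted carbons through a boat-shaped closure.
- Next in likelihood are capture of the cation at C3 through the easier chair, and methyl transfer from aluminium.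
- The fallback sets out from 21 and comes back at 23.
- First, the isopropenyl group of 21 is masked by radical thiol–ene addition of thiophenol. The thiyl radical adds reversibly, and the unhindered 1,1-disubstituted alkene is the one that is trapped. This gives the primary phenyl sulfide F1.
- With no second arm that can be protonated, the known Brønsted acid closure is safe for the configuration. Neat formic acid at room temperature opens the pyran reversibly and lets the cation try repeatedly until it closes on C1, giving the bicyclic sulfide F2.
- One equivalent of mCPBA at −78 °C gives the sulfoxide F3. Thermal syn elimination (toluene, 110 °C, CaCO3) has only the C31–H to take and restores the isopropenyl group of 23.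

**Step 12.**
- O-alkylation at O4, decomposition of the homoallylic triflate before it is consumed, or poor facial selectivity at C5 may intervene. A mono-phenolate is a weaker carbon nucleophile than the dianions on which this reaction type is established.
- The fallback sets out from 17 and comes back at 21.
- Chelation-controlled demethylation of O2 with BCl3 at −78 °C gives the acylresorcinol F4.
- Its dilithium dianion (two equivalents of LiHMDS) is alkylated with 19, under the same pyran relay, to give the enolic dienone F5.
- O-methylation of the vinylogous acid with trimethylsilyldiazomethane returns 21.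

**Step 7.**
- Closure onto O4 instead of O9, or acid-induced hydration or migration of the prenyl alkene, may compete, because both alkenes give tertiary cations.
- The fallback sets out from 13 and comes back at 14.
- The acetals are cleaved under conditions too mild for closure, and 13 is isolated.
- The pyran is then closed without Brønsted acid by cobalt-catalysed hydrogen-atom-transfer hydroalkoxylation (Co(salen), a silane, an N-fluoropyridinium oxidant). This reaction selects the 1,1-disubstituted alkene over the trisubstituted one for steric reasons. No new compound is made (F0).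

**Step 4.**
- E2 elimination on the β-branched iodide, or a sluggish SN2 reaction with a hindered, basic aryllithium, may dominate.
- The fallback sets out from 6 and 4 and comes back at 8.
- Aryllithium 7 is quenched with iodine to give the aryl iodide F6.
- Iodide 4 is converted with activated zinc and LiCl into the alkylzinc iodide F7.
- The two are joined by Negishi coupling (Pd, bulky biaryl phosphine). The stereocentre is β to zinc and is not at risk.

**Step 1.**
- Enzymatic discrimination of a stereocentre β to the hydroxyl may be too weak to give both halves enantiopure in one pass.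
- The fallback sets out from 1 and comes back at 2 and 18.
- Esterification of 1 with (S)-2-methoxy-2-phenylacetic acid (DCC, DMAP) gives the diastereomeric esters (S)-lavandulyl (S)-O-methylmandelate F8 and (R)-lavandulyl (S)-O-methylmandelate F9.
- These are separated by chromatography or crystallisation and saponified separately with LiOH.

## Further compounds

F1 | step 13 | phenyl sulfide from thiol–ene addition to 21 | CC(CSc1ccccc1)[C@@H](CC=C(C)C)C[C@@]12C[C@@H](CC=C(C)C)C(C)(C)OC2=C(CC=C(C)C)C(OC)=C(C(=O)c3ccc(O[Si](C(C)C)(C(C)C)C(C)C)c(OC)c3)C1=O
F2 | step 13 | bicyclic sulfide | CC(CSc1ccccc1)[C@@H](CC=C(C)C)C[C@@]12C[C@@H](CC=C(C)C)C(C)(C)[C@@](CC=C(C)C)(C(OC)=C(C(=O)c3ccc(O[Si](C(C)C)(C(C)C)C(C)C)c(OC)c3)C1=O)C2=O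
F3 | step 13 | bicyclic sulfoxide | CC(CS(=O)c1ccccc1)[C@@H](CC=C(C)C)C[C@@]12C[C@@H](CC=C(C)C)C(C)(C)[C@@](CC=C(C)C)(C(OC)=C(C(=O)c3ccc(O[Si](C(C)C)(C(C)C)C(C)C)c(OC)c3)C1=O)C2=O
F4 | step 12 | O2-demethylated acylresorcinol | CC1(C)Oc2c(CC=C(C)C)c(O)c(C(=O)c3ccc(O[Si](C(C)C)(C(C)C)C(C)C)c(OC)c3)c(O)c2C[C@H]1CC=C(C)C
F5 | step 12 | enolic chromane-fused dienone | C=C(C)[C@@H](CC=C(C)C)C[C@@]12C[C@@H](CC=C(C)C)C(C)(C)OC2=C(CC=C(C)C)C(O)=C(C(=O)c3ccc(O[Si](C(C)C)(C(C)C)C(C)C)c(OC)c3)C1=O
F0 | step 7 | none | none
F6 | step 4 | 2-iodo-5-methoxy-1,3-bis(methoxymethoxy)benzene | COCOc1cc(OC)cc(OCOC)c1I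
F7 | step 4 | (S)-lavandulylzinc iodide | C=C(C)[C@H](CC=C(C)C)C[Zn]I
F8 | step 1 | (S)-lavandulyl (S)-2-methoxy-2-phenylacetate | C=C(C)[C@H](CC=C(C)C)COC(=O)[C@@H](OC)c1ccccc1
F9 | step 1 | (R)-lavandulyl (S)-2-methoxy-2-phenylacetate | C=C(C)[C@@H](CC=C(C)C)COC(=O)[C@@H](OC)c1ccccc1
A1 | alternative 1 | ring A methyl enol ether | COC1=C(CC=C(C)C)C(C)(C)[C@H](CC=C(C)C)C[C@H]1C[C@H](CC=C(C)C)C(C)=C
A2 | alternative 1 | malonyl dichloride | O=C(Cl)CC(=O)Cl
A3 | alternative 1 | 7-exo bicyclic trione without aroyl group | C=C(C)[C@@H](CC=C(C)C)C[C@]12C[C@@H](CC=C(C)C)C(C)(C)[C@](CC=C(C)C)(C(=O)C=C1O)C2=O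
A4 | alternative 2 | 3-prenyl-5-lavandulyl vanilloylphloroglucinol | C=C(C)[C@@H](CC=C(C)C)Cc1c(O)c(CC=C(C)C)c(O)c(C(=O)c2ccc(O)c(OC)c2)c1O
A5 | alternative 2 | 3-acetoxy-3-methyl-2-methylenebutanal | C=C(C=O)C(C)(C)OC(C)=O
A6 | alternative 2 | 7-exo-formyl bicycle | C=C(C)[C@@H](CC=C(C)C)C[C@@]12C[C@H](C=O)C(C)(C)[C@@](CC=C(C)C)(C(=O)C(C(=O)c3ccc(O)c(OC)c3)=C1O)C2=O
A7 | alternative 3 | ring A acetyl keto ester | C=C(C)[C@@H](CC=C(C)C)C[C@]1(C(=O)OC)C[C@@H](CC=C(C)C)C(C)(C)[C@@](CC=C(C)C)(C(C)=O)C1=O
A8 | alternative 3 | 7-endo bicyclic trione without aroyl group | C=C(C)[C@@H](CC=C(C)C)C[C@@]12C[C@@H](CC=C(C)C)C(C)(C)[C@@](CC=C(C)C)(C(=O)C=C1O)C2=O
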